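**Plan**

1. Numbering: C1–C4 ring A (C1 oxygenated, C3 isopropenyl), C5 spiro, C6–C10 ring B. The last cuts are the C9–OAc bond and the C1 senecioate.
2. The 6-methyl-6-en-8-one is traced back to a ring B 1,3-dione (C6, C8) by enol ether formation, methyl addition at C6 and transposition.
3. Enabling feature: spiro C5 carries C6 and the methyl-bearing C10, and C8 is oxygenated 1,3 to C6. Ring B is therefore a latent cyclohexane-1,3-dione, cut at C5–C10 and C7–C8 into a 2-acetylcyclopentanone (ring A, C6, C7) and a crotonoyl unit (C8–C10 and the methyl).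
4. Forward: (R)-limonene is cleaved and re-closed to ring A; the Michael–Claisen annulation builds ring B; then C1 reduction, ring B adjustment, C1 esterification and C9 acetoxylation.
5. Stereochemistry: C3 from (R)-limonene; C5 by addition anti to the isopropenyl group; C10 by the (S,S)-t-Bu-box copper catalyst; C1 by hydride attack anti to C10; C9 by acetoxylation anti to the C10 methyl.

Key step: step 7

Remark: diketone 7 is written as its trans diketo tautomer. It is largely enolised and its acetyl-bearing carbon is configurationally labile, which does not matter because C5 is set in step 7.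

**Route**

Step 1
Reactants: 1 (R)-limonene
Product: 2 (4R)-limonene 1,2-oxide (cis/trans mixture at the epoxide carbons)
Conditions: mCPBA (1.0 equiv), CH2Cl2, 0 °C
Reagents that add atoms: 3-chloroperoxybenzoic acid, OOC(=O)c1cccc(Cl)c1
Why: Prilezhaev epoxidation is faster at the electron-richer trisubstituted ring alkene than at the 1,1-disubstituted isopropenyl group, and the epoxide configuration is irrelevant because both carbons become carbonyl carbons in step 2.

Step 2
Reactants: 2 (4R)-limonene 1,2-oxide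
Product: 4 (3R)-6-oxo-3-(prop-1-en-2-yl)heptanal, via limonene-1,2-diol 3 (not isolated)
Conditions: H5IO6 (1.1 equiv), THF/H2O, 0 °C to rt
Reagents that add atoms: water, O
Why: Acid-mediated epoxide hydrolysis followed by periodate (Malaprade) glycol cleavage opens the ring between the two oxygenated carbons and leaves the stereocentre and the isopropenyl group untouched.

Step 3
Reactants: 4 (3R)-6-oxo-3-(prop-1-en-2-yl)heptanal
Product: 5 (3R)-6-oxo-3-(prop-1-en-2-yl)heptanoic acid
Conditions: NaClO2, NaH2PO4, 2-methylbut-2-ene (excess), t-BuOH/H2O, 0 °C to rt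
Reagents that add atoms: NaClO2 (sodium chlorite), [Na+].[O-]Cl=O
Why: Pinnick oxidation converts the aldehyde into the acid without touching the methyl ketone, while the alkene scavenger removes hypochlorous acid before it can reach the isopropenyl group.

Step 4
Reactants: 5 (3R)-6-oxo-3-(prop-1-en-2-yl)heptanoic acid
Product: 6 methyl (3R)-6-oxo-3-(prop-1-en-2-yl)heptanoate
Conditions: MeI, K2CO3, DMF, rt
Reagents that add atoms: iodomethane, CI
Why: SN2 O-methylation of the carboxylate is selective because carbonate is too weak a base to enolise the ketone.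

Step 5
Reactants: 6 methyl (3R)-6-oxo-3-(prop-1-en-2-yl)heptanoate
Product: 7 (2S,4R)-2-acetyl-4-(prop-1-en-2-yl)cyclopentan-1-one
Conditions: KOt-Bu (2.2 equiv), THF, 0 °C to rt; then 1 M HCl
Reagents that add atoms: none
Why: Intramolecular Claisen (Dieckmann-type) condensation, in which the ketone enolate on the methylene side closes the five-membered ring (5-exo-trig, favoured over seven-membered closure from the methyl side) and formation of the diketonate makes the closure irreversible.

Step 6
Reactants: 8 oxazolidin-2-one; 9 (E)-but-2-enoyl chloride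
Product: 10 3-[(E)-but-2-enoyl]oxazolidin-2-one
Conditions: n-BuLi (1.0 equiv), THF, −78 °C; then 9, −78 to 0 °C
Reagents that add atoms: none
Why: N-acylation of the lithiated oxazolidinone by the acid chloride at low temperature should give the imide with the E alkene intact.

Step 7
Reactants: 7 (2S,4R)-2-acetyl-4-(prop-1-en-2-yl)cyclopentan-1-one; 10 3-[(E)-but-2-enoyl]oxazolidin-2-one
Product: 12 (3R,5R,10S)-10-methyl-3-(prop-1-en-2-yl)spiro[4.5]decane-1,6,8-trione, via Michael adduct 11 (not isolated)
Conditions: Cu(OTf)2 (10 mol %), (S,S)-t-Bu-box [2,2′-(propane-2,2-diyl)bis((4S)-4-tert-butyl-4,5-dihydrooxazole)] (11 mol %), 4 Å MS, CH2Cl2, 0 °C to rt; silica plug, solvent switch to THF without purification; LiN(SiMe3)2 (1.5 equiv), THF, −78 to −20 °C; aq NH4Cl, then 1 M HCl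
Reagents that add atoms: none
Why: The divalent copper centre, carrying the bisoxazoline, binds imide 10 through both carbonyl oxygens in its s-cis form and the enol of 7 adds through C5 to the β-carbon (C10) to give 11; LiN(SiMe3)2 then deprotonates the acetyl methyl (C7), which acylates the imide carbonyl C8 with loss of oxazolidin-2-one, whose anion deprotonates the new 1,3-dione. The closest known reactions are chiral Lewis acid catalysed Michael additions of cyclic 1,3-dicarbonyl compounds to crotonoyl imides and the Michael–Claisen (dimedone-type) synthesis of cyclohexane-1,3-diones. Ring B closes by a 6-exo-trig Claisen (Dieckmann-type) acylation. C10 is set by the ligand: in the square-planar two-point complex the tert-butyl group covers the Re face of the β-carbon, so C5 attacks the Si face; C5 is set by the substrate, the acceptor approaching the enol face anti to the C3 isopropenyl group, which leaves C10 trans and the acetyl carbon C6 cis to isopropenyl. The step needs C–C bond formation at the fully substituted C5 and ring closure from C7, not from C2 or C9: the high enol content of the 1,3-diketone secures the first, and the second follows because the bulky amide removes the unhindered methyl proton fastest and only closure from C7 ends in a stabilised dione enolate. The non-nucleophilic base also spares the non-enolisable C1/C6 diketone from retro-Claisen cleavage.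

Step 8
Reactants: 12 (3R,5R,10S)-10-methyl-3-(prop-1-en-2-yl)spiro[4.5]decane-1,6,8-trione
Product: 13 (1S,3R,5R,10S)-1-hydroxy-10-methyl-3-(prop-1-en-2-yl)spiro[4.5]decane-6,8-dione
Conditions: NaOH (1.0 equiv), EtOH/H2O, 0 °C; NaBH4 (1.5 equiv); then 1 M HCl to pH 3
Reagents that add atoms: none
Why: Borohydride reduction of a ketone, in which the ring B dione is masked as its sodium enolate so that only C1 is reduced, and hydride should enter from the face flanked by the flat C6 and away from the sp3 C10 with its methyl group, placing the hydroxyl cis to C10 (1S).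

Step 9
Reactants: 13 (1S,3R,5R,10S)-1-hydroxy-10-methyl-3-(prop-1-en-2-yl)spiro[4.5]decane-6,8-dione
Product: 14 (1S,3R,5R,10S)-1-hydroxy-8-methoxy-10-methyl-3-(prop-1-en-2-yl)spiro[4.5]dec-7-en-6-one
Conditions: MeOH, TsOH·H2O (5 mol %), 3 Å MS, rt
Reagents that add atoms: methanol, CO
Why: Acid-catalysed enol etherification of a 1,3-dione, in which methanol attacks the unhindered C8 carbonyl and not C6 next to the quaternary C5, so the vinylogous ester keeps its carbonyl at C6.

Step 10
Reactants: 14 (1S,3R,5R,10S)-1-hydroxy-8-methoxy-10-methyl-3-(prop-1-en-2-yl)spiro[4.5]dec-7-en-6-one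
Product: 15 (1S,3R,5R,10S)-8-methoxy-10-methyl-3-(prop-1-en-2-yl)-1-[(triethylsilyl)oxy]spiro[4.5]dec-7-en-6-one
Conditions: Et3SiCl, imidazole, DMAP (cat.), DMF, rt
Reagents that add atoms: chlorotriethylsilane, CC[Si](Cl)(CC)CC
Why: Silylation of the secondary alcohol removes the C1 alkoxide that would otherwise form in step 11 and open ring A by retro-aldol cleavage of C1–C5.

Step 11
Reactants: 15 (1S,3R,5R,10S)-8-methoxy-10-methyl-3-(prop-1-en-2-yl)-1-[(triethylsilyl)oxy]spiro[4.5]dec-7-en-6-one
Product: 18 (1S,3R,5S,10S)-1-hydroxy-6,10-dimethyl-3-(prop-1-en-2-yl)spiro[4.5]dec-6-en-8-one, via tertiary carbinol 16 (not isolated), via silyl enone 17 (not isolated)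
Conditions: MeLi (3 equiv), THF, −78 to 0 °C; then 1 M HCl, THF, rt
Reagents that add atoms: methyllithium (MeLi), [Li]C
Why: Stork–Danheiser transposition, in which MeLi adds 1,2 to the C6 carbonyl of the vinylogous ester (C5 has no proton to lose), aqueous acid hydrolyses the enol ether with loss of the tertiary hydroxyl to give the 6-methyl-6-en-8-one, and the same acid cleaves the triethylsilyl ether.

Step 12
Reactants: 18 (1S,3R,5S,10S)-1-hydroxy-6,10-dimethyl-3-(prop-1-en-2-yl)spiro[4.5]dec-6-en-8-one
Product: 19 (1S,3R,5S,10S)-6,10-dimethyl-8-oxo-3-(prop-1-en-2-yl)spiro[4.5]dec-6-en-1-yl 3-methylbut-2-enoate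
Conditions: 3-methylbut-2-enoyl chloride, pyridine, DMAP (cat.), CH2Cl2, 0 °C to rt
Reagents that add atoms: 3-methylbut-2-enoyl chloride, CC(C)=CC(=O)Cl
Why: DMAP-catalysed acylation of the secondary alcohol with the acid chloride, with the weak base pyridine chosen to limit vinylketene formation and hence the deconjugated ester.

Step 13
Reactants: 19 (1S,3R,5S,10S)-6,10-dimethyl-8-oxo-3-(prop-1-en-2-yl)spiro[4.5]dec-6-en-1-yl 3-methylbut-2-enoate
Product: 20 (1S,3R,5S,9S,10R)-9-(acetyloxy)-6,10-dimethyl-8-oxo-3-(prop-1-en-2-yl)spiro[4.5]dec-6-en-1-yl 3-methylbut-2-enoate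
Conditions: Mn(OAc)3·2H2O (3 equiv), benzene, reflux, Dean–Stark
Reagents that add atoms: manganese triacetate dihydrate, CC(=O)[O-].CC(=O)[O-].CC(=O)[O-].[Mn+3].O.O
Why: α′-Acetoxylation of an enone by the acetate of trivalent manganese, in which the manganese enolate transfers acetate to C9, the only α′ position, from the ring B face opposite the adjacent C10 methyl and the C1 ester, which should give the 9,10-trans (9S) acetate while the esters and the isopropenyl group stay inert.

**Compound list**

1 | (R)-limonene, (4R)-1-methyl-4-(prop-1-en-2-yl)cyclohex-1-ene | CC1=CC[C@@H](CC1)C(C)=C | starting material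
2 | (4R)-limonene 1,2-oxide, (4R)-1-methyl-4-(prop-1-en-2-yl)-7-oxabicyclo[4.1.0]heptane, cis/trans mixture | CC12OC1C[C@@H](CC2)C(C)=C | intermediate
3 | (4R)-1-methyl-4-(prop-1-en-2-yl)cyclohexane-1,2-diol (limonene-1,2-diol, formed and cleaved in the flask) | CC1(O)C(O)C[C@@H](CC1)C(C)=C | intermediate
4 | (3R)-6-oxo-3-(prop-1-en-2-yl)heptanal | CC(=O)CC[C@H](CC=O)C(C)=C | intermediate
5 | (3R)-6-oxo-3-(prop-1-en-2-yl)heptanoic acid | CC(=O)CC[C@H](CC(=O)O)C(C)=C | intermediate
6 | methyl (3R)-6-oxo-3-(prop-1-en-2-yl)heptanoate | CC(=O)CC[C@H](CC(=O)OC)C(C)=C | intermediate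
7 | (2S,4R)-2-acetyl-4-(prop-1-en-2-yl)cyclopentan-1-one (trans diketo form drawn; enolised, acetyl-bearing carbon labile) | C=C(C)[C@H]1CC(=O)[C@@H](C1)C(C)=O | intermediate
8 | oxazolidin-2-one | O=C1NCCO1 | starting material
9 | (E)-but-2-enoyl chloride (crotonyl chloride) | C/C=C/C(=O)Cl | starting material
10 | 3-[(E)-but-2-enoyl]oxazolidin-2-one | C/C=C/C(=O)N1CCOC1=O | intermediate
11 | 3-[(3S)-3-[(1S,4R)-1-acetyl-2-oxo-4-(prop-1-en-2-yl)cyclopentyl]butanoyl]oxazolidin-2-one (Michael adduct, formed and cyclised without isolation) | C=C(C)[C@H]1CC(=O)[C@](C1)(C(C)=O)[C@@H](C)CC(=O)N1CCOC1=O | intermediate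
12 | (3R,5R,10S)-10-methyl-3-(prop-1-en-2-yl)spiro[4.5]decane-1,6,8-trione (C10 trans, C6 cis to isopropenyl) | C=C(C)[C@H]1CC(=O)[C@]2(C1)C(=O)CC(=O)C[C@@H]2C | intermediate
13 | (1S,3R,5R,10S)-1-hydroxy-10-methyl-3-(prop-1-en-2-yl)spiro[4.5]decane-6,8-dione (OH cis to C10) | C=C(C)[C@H]1C[C@H](O)[C@]2(C1)C(=O)CC(=O)C[C@@H]2C | intermediate
14 | (1S,3R,5R,10S)-1-hydroxy-8-methoxy-10-methyl-3-(prop-1-en-2-yl)spiro[4.5]dec-7-en-6-one | C=C(C)[C@H]1C[C@H](O)[C@]2(C1)C(=O)C=C(OC)C[C@@H]2C | intermediate
15 | (1S,3R,5R,10S)-8-methoxy-10-methyl-3-(prop-1-en-2-yl)-1-[(triethylsilyl)oxy]spiro[4.5]dec-7-en-6-one | C=C(C)[C@H]1C[C@H](O[Si](CC)(CC)CC)[C@]2(C1)C(=O)C=C(OC)C[C@@H]2C | intermediate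
16 | (1S,3R,10S)-8-methoxy-6,10-dimethyl-3-(prop-1-en-2-yl)-1-[(triethylsilyl)oxy]spiro[4.5]dec-7-en-6-ol (either C6 epimer, formed and transposed in the flask) | C=C(C)[C@H]1C[C@H](O[Si](CC)(CC)CC)[C@]2(C1)C(C)(O)C=C(OC)C[C@@H]2C | intermediate
17 | (1S,3R,5S,10S)-6,10-dimethyl-3-(prop-1-en-2-yl)-1-[(triethylsilyl)oxy]spiro[4.5]dec-6-en-8-one (desilylated in the flask) | C=C(C)[C@H]1C[C@H](O[Si](CC)(CC)CC)[C@]2(C1)C(C)=CC(=O)C[C@@H]2C | intermediate
18 | (1S,3R,5S,10S)-1-hydroxy-6,10-dimethyl-3-(prop-1-en-2-yl)spiro[4.5]dec-6-en-8-one | C=C(C)[C@H]1C[C@H](O)[C@]2(C1)C(C)=CC(=O)C[C@@H]2C | intermediate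
19 | (1S,3R,5S,10S)-6,10-dimethyl-8-oxo-3-(prop-1-en-2-yl)spiro[4.5]dec-6-en-1-yl 3-methylbut-2-enoate | C=C(C)[C@H]1C[C@H](OC(=O)C=C(C)C)[C@]2(C1)C(C)=CC(=O)C[C@@H]2C | intermediate
20 | (1S,3R,5S,9S,10R)-9-(acetyloxy)-6,10-dimethyl-8-oxo-3-(prop-1-en-2-yl)spiro[4.5]dec-6-en-1-yl 3-methylbut-2-enoate (CNP0218315.1) | C=C(C)[C@H]1C[C@H](OC(=O)C=C(C)C)[C@]2(C1)C(C)=CC(=O)[C@@H](OC(C)=O)[C@@H]2C | target

**Step count**

Total: 13 steps. Longest linear sequence: 12 steps (steps 1–5 and 7–13, from (R)-limonene); step 6 is a one-step branch.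

**Steps most likely to fail**

Step 7. Three processes may spoil it. The chelating diketone may tie up the copper centre so that the imide is no longer activated. The ligand-controlled acceptor face and the substrate-controlled donor face may pair poorly, eroding selectivity at C5 and C10. The amide base may enolise the imide at C9 and so open a retro-Michael path. The fallback sets out from 7 and returns at 12. Diketone 7 is added to (E)-but-2-enal under iminium catalysis with (R)-α,α-diphenylprolinol trimethylsilyl ether and benzoic acid in toluene. The iminium ion of this catalyst exposes the Si face of the β-carbon, and the donor again reacts anti to the isopropenyl group, to give the aldehyde (3S)-3-[(1S,4R)-1-acetyl-2-oxo-4-(prop-1-en-2-yl)cyclopentyl]butanal F1. Pinnick oxidation (NaClO2, NaH2PO4, 2-methylbut-2-ene) gives the acid (3S)-3-[(1S,4R)-1-acetyl-2-oxo-4-(prop-1-en-2-yl)cyclopentyl]butanoic acid F2, and MeI with K2CO3 in DMF gives the ester methyl (3S)-3-[(1S,4R)-1-acetyl-2-oxo-4-(prop-1-en-2-yl)cyclopentyl]butanoate F3. LiN(SiMe3)2 in THF at −78 to 0 °C then closes C7 onto the ester carbonyl to give 12. Because an ester α-proton is less acidic than the ketone methyl protons, enolisation at C9 and the retro-Michael path are avoided.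

Step 8. Hydride delivery to C1 may show poor facial selectivity, since it rests only on the difference between the C6 and C10 flanks of the spiro centre. The fallback sets out from 12 and returns at 14, replacing substrate control by reagent control. Trione 12 is first O-methylated (MeOH, TsOH, 3 Å MS) at the unhindered C8 oxygen to give the keto enol ether (3R,5R,10S)-8-methoxy-10-methyl-3-(prop-1-en-2-yl)spiro[4.5]dec-7-ene-1,6-dione F4. Corey–Bakshi–Shibata reduction with (R)-2-methyl-CBS-oxazaborolidine and catecholborane in toluene at −78 °C should then distinguish the quaternary C5 from the C2 methylene at the C1 ketone and give the (1S) alcohol 14. Catecholborane at this temperature leaves the isopropenyl group and the vinylogous ester alone.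

Step 13. Acetate transfer to C9 may be poorly face-selective, or the oxidation may be sluggish or go on to a second acetoxylation on advanced material. The fallback sets out from 15 and returns at 20, using enolate oxidation on a C1-protected enone. Compound 15 is treated with MeLi as in step 11 but quenched with cold aqueous oxalic acid, which transposes the enone and keeps the silyl ether, so that silyl enone 17 is isolated. Kinetic deprotonation at C9 with LiN(i-Pr)2 in THF at −78 °C and oxidation with 3-phenyl-2-(phenylsulfonyl)oxaziridine, entering anti to the C10 methyl, gives the ketol (1S,3R,5S,9S,10R)-9-hydroxy-6,10-dimethyl-3-(prop-1-en-2-yl)-1-[(triethylsilyl)oxy]spiro[4.5]dec-6-en-8-one F5. Ac2O, pyridine and DMAP give the acetate (1S,3R,5S,9S,10R)-6,10-dimethyl-8-oxo-3-(prop-1-en-2-yl)-1-[(triethylsilyl)oxy]spiro[4.5]dec-6-en-9-yl acetate F6. HF·pyridine in THF frees the alcohol (1S,3R,5S,9S,10R)-1-hydroxy-6,10-dimethyl-8-oxo-3-(prop-1-en-2-yl)spiro[4.5]dec-6-en-9-yl acetate F7, and acylation with 3-methylbut-2-enoyl chloride, pyridine and DMAP gives 20.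

**Further compounds**

F1 | step 7 | (3S)-3-[(1S,4R)-1-acetyl-2-oxo-4-(prop-1-en-2-yl)cyclopentyl]butanal | C=C(C)[C@H]1CC(=O)[C@](C1)(C(C)=O)[C@@H](C)CC=O
F2 | step 7 | (3S)-3-[(1S,4R)-1-acetyl-2-oxo-4-(prop-1-en-2-yl)cyclopentyl]butanoic acid | C=C(C)[C@H]1CC(=O)[C@](C1)(C(C)=O)[C@@H](C)CC(=O)O
F3 | step 7 | methyl (3S)-3-[(1S,4R)-1-acetyl-2-oxo-4-(prop-1-en-2-yl)cyclopentyl]butanoate | C=C(C)[C@H]1CC(=O)[C@](C1)(C(C)=O)[C@@H](C)CC(=O)OC
F4 | step 8 | (3R,5R,10S)-8-methoxy-10-methyl-3-(prop-1-en-2-yl)spiro[4.5]dec-7-ene-1,6-dione | C=C(C)[C@H]1CC(=O)[C@]2(C1)C(=O)C=C(OC)C[C@@H]2C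
F5 | step 13 | (1S,3R,5S,9S,10R)-9-hydroxy-6,10-dimethyl-3-(prop-1-en-2-yl)-1-[(triethylsilyl)oxy]spiro[4.5]dec-6-en-8-one | C=C(C)[C@H]1C[C@H](O[Si](CC)(CC)CC)[C@]2(C1)C(C)=CC(=O)[C@@H](O)[C@@H]2C
F6 | step 13 | (1S,3R,5S,9S,10R)-6,10-dimethyl-8-oxo-3-(prop-1-en-2-yl)-1-[(triethylsilyl)oxy]spiro[4.5]dec-6-en-9-yl acetate | C=C(C)[C@H]1C[C@H](O[Si](CC)(CC)CC)[C@]2(C1)C(C)=CC(=O)[C@@H](OC(C)=O)[C@@H]2C
F7 | step 13 | (1S,3R,5S,9S,10R)-1-hydroxy-6,10-dimethyl-8-oxo-3-(prop-1-en-2-yl)spiro[4.5]dec-6-en-9-yl acetate | C=C(C)[C@H]1C[C@H](O)[C@]2(C1)C(C)=CC(=O)[C@@H](OC(C)=O)[C@@H]2C
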